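**Retrosynthetic overview**
- Yanuthone L comes from an iodide-mediated anodic, dehydrogenative 3-exo closure of a β-hydroxy ketone (C3–OH onto C2–H). This is the last step. It builds the quaternary epoxide carbon, and the cis-fusion to the C3 oxygen forces its configuration.
- The β-hydroxy ketone comes from C2-alkylation of the kinetic enolate of a 4-acetoxy-3-methyl-5-silyloxycyclohex-2-enone with an ω-silyloxy (E,E,E)-farnesyl bromide.
- The enone comes from (1S,2R)-toluene cis-dihydrodiol, which supplies C3, C4 and the C5-methyl alkene. The four steps are mono-silylation, acetylation, diimide reduction and allylic oxidation.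
- The chain comes from (E,E)-farnesol by SeO2 ω-oxidation. The only ring formed in the route is the epoxide.

Assumptions:
- Enantiopure (1S,2R)-toluene cis-dihydrodiol is purchased.
- The C2 epimers of 12 and 13 are irrelevant, because C2 is re-functionalised in Step 12.
- In the cyclohexenone intermediates, ring carbons are numbered as in the target: C1 carbonyl, C2 chain-bearing, C3 O, C4 OAc, C5 Me, C6 =CH.

---

**Step 1**
Reactants: 1, (1S,2R)-3-methylcyclohexa-3,5-diene-1,2-diol
Product: 2, (1S,2R)-3-methyl-1-[(triethylsilyl)oxy]cyclohexa-3,5-dien-2-ol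
Conditions: TESCl (1.05 equiv), imidazole, DMF, −20 → 0 °C
Reagents that add atoms: TESCl, CC[Si](Cl)(CC)CC
Why: Regioselective silylation of the less hindered C1–OH, the oxygen that later becomes the epoxide oxygen; no stereocentre is touched.

**Step 2**
Reactants: 2
Product: 3, (1S,2R)-3-methyl-1-[(triethylsilyl)oxy]cyclohexa-3,5-dien-2-yl acetate
Conditions: Ac2O, pyridine, DMAP (cat.), CH2Cl2, 0 °C
Reagents that add atoms: Ac2O, CC(=O)OC(C)=O
Why: Acylation of the remaining allylic OH installs the final C4 acetate and deactivates the C4–H towards radical abstraction in Step 4.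

**Step 3**
Reactants: 3
Product: 4, (1S,2R)-3-methyl-1-[(triethylsilyl)oxy]cyclohex-3-en-2-yl acetate
Conditions: 2-nitrobenzenesulfonylhydrazide (NBSH), Et3N, CH2Cl2, −20 °C → rt
Reagents that add atoms: none (only H is delivered)
Why: Diimide reduction is chemoselective for the less substituted, less hindered cis-disubstituted alkene of the diene; the trisubstituted methyl alkene is untouched and no stereocentre is created.

**Step 4**
Reactants: 4
Product: 5, (4R,5S)-4-acetoxy-3-methyl-5-[(triethylsilyl)oxy]cyclohex-2-en-1-one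
Conditions: Rh2(cap)4 (1 mol %), 70% aq. TBHP, K2CO3, CH2Cl2, rt
Reagents that add atoms: TBHP, CC(C)(C)OO (supplies the carbonyl O)
Why: Doyle-type allylic C–H oxidation occurs at the only ring CH2 allylic to the alkene, giving the β-methyl enone; the acyloxy group deactivates the C4–H.

**Step 5**
Reactants: 6, (2E,6E)-farnesol
Product: 7, (2E,6E)-farnesyl acetate
Conditions: Ac2O, pyridine, DMAP, CH2Cl2, 0 °C
Reagents that add atoms: Ac2O, CC(=O)OC(C)=O
Why: The acetate deactivates the proximal alkene so that SeO2 attacks the terminal one in Step 6.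

**Step 6**
Reactants: 7
Product: 8, (2E,6E,10E)-12-hydroxy-3,7,11-trimethyldodeca-2,6,10-trien-1-yl acetate
Conditions: SeO2 (5 mol %), TBHP (3 equiv, in decane), CH2Cl2, 0 °C → rt
Reagents that add atoms: TBHP, CC(C)(C)OO (supplies the O of the new OH)
Why: Umbreit–Sharpless allylic oxidation hits the most electron-rich, most remote alkene and gives the E-allylic alcohol from the methyl trans to the chain.

**Step 7**
Reactants: 8
Product: 9, the 12-O-TBS ether of 8
Conditions: TBSCl, imidazole, DMF, rt
Reagents that add atoms: TBSCl, CC(C)(C)[Si](C)(C)Cl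
Why: Silylation of the only free OH.

**Step 8**
Reactants: 9
Product: 10, (2E,6E,10E)-12-[(tert-butyldimethylsilyl)oxy]-3,7,11-trimethyldodeca-2,6,10-trien-1-ol
Conditions: K2CO3, MeOH, rt
Reagents that add atoms: none
Why: Methanolysis removes the acetate; the primary TBS ether survives.

**Step 9**
Reactants: 10
Product: 11, (2E,6E,10E)-1-bromo-12-(TBSO)-3,7,11-trimethyldodeca-2,6,10-triene
Conditions: CBr4, PPh3, CH2Cl2, 0 °C; used crude at once
Reagents that add atoms: CBr4, BrC(Br)(Br)Br
Why: Appel-type SN2 bromination of a primary allylic alcohol with retention of all alkene geometries.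

**Step 10**
Reactants: 5 and 11
Product: 12, (4R,5S)-4-acetoxy-6-[(2E,6E,10E)-12-(TBSO)-3,7,11-trimethyldodeca-2,6,10-trien-1-yl]-3-methyl-5-(TESO)cyclohex-2-en-1-one, as C6 epimers
Conditions: LDA (1.05 equiv), THF, −78 °C, 30 min; then HMPA, 11 (1.5 equiv), −78 → −40 °C
Reagents that add atoms: none beyond the numbered reactant 11
Why: LDA deprotonates kinetically at the only enolizable α′ carbon (C2), and SN2 alkylation with the primary allylic bromide keeps the E geometry; the new C2 stereocentre is irrelevant because it is destroyed in Step 12.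

**Step 11**
Reactants: 12
Product: 13, (4R,5S)-4-acetoxy-5-hydroxy-6-[(2E,6E,10E)-12-hydroxy-3,7,11-trimethyldodeca-2,6,10-trien-1-yl]-3-methylcyclohex-2-en-1-one, as C6 epimers
Conditions: HF·pyridine, pyridine/THF, 0 °C → rt
Reagents that add atoms: none
Why: Buffered fluoride removes both silyl ethers at once while the acetate, enone and trienes survive; this gives the β-hydroxy ketone needed for the closure.

**Step 12**
Reactants: 13
Product: 14, yanuthone L
Conditions: nBu4NI (30 mol %), Cs2CO3 (1.5 equiv), MeCN, undivided cell, graphite anode / Pt cathode, 3 mA constant current, rt, ~2.5 F/mol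
Reagents that add atoms: none (net loss of H2)
Why: Proposed new method: anodic oxidation of I⁻ gives I2/"I⁺", which iodinates the C2 enolate far faster than the isolated trisubstituted alkenes. The tertiary α-iodo ketone whose iodine is anti to the C3 oxygen is then closed by C3–O⁻ in a Darzens-type 3-exo-tet displacement, regenerating I⁻ while H⁺ is reduced to H2 at the cathode. Because a cis-fused epoxide is the only possible geometry, the C3 configuration from the diol fixes the C2 quaternary centre, and the C2 epimers of 13 converge through the enol. The closest known reactions are halide-mediated electrochemical α-halogenation of ketones and the Darzens ring closure of α-halo-β-hydroxy ketones.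

---

**Compound list**

1 | (1S,2R)-3-methylcyclohexa-3,5-diene-1,2-diol | O[C@@H]1C(C)=CC=C[C@@H]1O | starting material
2 | (1S,2R)-3-methyl-1-(triethylsilyloxy)cyclohexa-3,5-dien-2-ol | CC[Si](CC)(CC)O[C@H]1C=CC=C(C)[C@H]1O | intermediate
3 | (1S,2R)-3-methyl-1-(triethylsilyloxy)cyclohexa-3,5-dien-2-yl acetate | CC[Si](CC)(CC)O[C@H]1C=CC=C(C)[C@H]1OC(C)=O | intermediate
4 | (1S,2R)-3-methyl-1-(triethylsilyloxy)cyclohex-3-en-2-yl acetate | CC[Si](CC)(CC)O[C@H]1CCC=C(C)[C@H]1OC(C)=O | intermediate
5 | (4R,5S)-4-acetoxy-3-methyl-5-(triethylsilyloxy)cyclohex-2-en-1-one | CC[Si](CC)(CC)O[C@H]1CC(=O)C=C(C)[C@H]1OC(C)=O | intermediate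
6 | (2E,6E)-farnesol | CC(C)=CCC/C(C)=C/CC/C(C)=C/CO | starting material
7 | (2E,6E)-farnesyl acetate | CC(C)=CCC/C(C)=C/CC/C(C)=C/COC(C)=O | intermediate
8 | (2E,6E,10E)-12-hydroxy-3,7,11-trimethyldodeca-2,6,10-trien-1-yl acetate | OC/C(C)=C/CC/C(C)=C/CC/C(C)=C/COC(C)=O | intermediate
9 | 12-TBS ether of 8 | CC(C)(C)[Si](C)(C)OC/C(C)=C/CC/C(C)=C/CC/C(C)=C/COC(C)=O | intermediate
10 | (2E,6E,10E)-12-(TBSO)-3,7,11-trimethyldodeca-2,6,10-trien-1-ol | CC(C)(C)[Si](C)(C)OC/C(C)=C/CC/C(C)=C/CC/C(C)=C/CO | intermediate
11 | (2E,6E,10E)-1-bromo-12-(TBSO)-3,7,11-trimethyldodeca-2,6,10-triene | CC(C)(C)[Si](C)(C)OC/C(C)=C/CC/C(C)=C/CC/C(C)=C/CBr | intermediate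
12 | C2-alkylated enone (C6 epimers) | CC[Si](CC)(CC)O[C@H]1C(C/C=C(\C)CC/C=C(\C)CC/C=C(\C)CO[Si](C)(C)C(C)(C)C)C(=O)C=C(C)[C@H]1OC(C)=O | intermediate
13 | diol-ketone (C6 epimers) | O[C@H]1C(C/C=C(\C)CC/C=C(\C)CC/C=C(\C)CO)C(=O)C=C(C)[C@H]1OC(C)=O | intermediate
14 | yanuthone L, (1R,5R,6R)-1-[(2E,6E,10E)-12-hydroxy-3,7,11-trimethyldodeca-2,6,10-trienyl]-4-methyl-2-oxo-7-oxabicyclo[4.1.0]hept-3-en-5-yl acetate | CC(=O)O[C@@H]1C(C)=CC(=O)[C@]2(C/C=C(\C)CC/C=C(\C)CC/C=C(\C)CO)O[C@H]12 | target

---

**Total steps:** 12.
**Longest linear sequence:** 8 steps, from farnesol (Steps 5 → 6 → 7 → 8 → 9 → 10 → 11 → 12). From the diol it is 7 steps (Steps 1–4, then 10–12).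

**Three steps most likely to fail**

1. **Step 12 (proposed new electrochemical closure).** Iodination of the γ-position or of the alkenes, acetate migration, or retro-aldol could compete.
   - Fallback (known chemistry): treat 13 with TMSOTf/Et3N to give the silyl enol ether with TMS-protected OH groups.
   - Brominate with NBS at −78 °C to give the tertiary α-bromo ketone.
   - Add TBAF in THF at 0 °C to unmask the C3 alkoxide and effect the Darzens-type closure, then remove the remaining TMS ether on work-up.
2. **Step 10 (enolate alkylation).** β-Elimination of the C3 silyloxy group, which would lead to aromatisation, or γ-deprotonation could lower the yield.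
   - Fallback: make the silyl enol ether of 5 by LDA/TMSCl quench. Then run a neutral Pd(0)-catalysed Tsuji–Trost allylation with the methyl carbonate of 10 (from 10 and ClCO2Me), which needs no strong base and gives linear, E-retentive coupling.
3. **Step 4 (Rh/TBHP allylic oxidation).** Regioselectivity and over-oxidation could be poor.
   - Fallback: Wohl–Ziegler bromination of 4 (NBS, AIBN), followed by Kornblum oxidation of the allylic bromide (DMSO, NaHCO3) to the enone. This is an ionic two-step route instead of the radical-peroxide one.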